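## Structural features

The target is a C25 labdane-type tetraol. A trans-fused decalin (ring A: C1–C5, C10; ring B: C5–C10) carries at C9 the arm C11–C12–C13(CH3)=C14–C15, and C15 is a secondary carbinol bonded to C5′ of a 4-methylfuran-2(5H)-one. Six stereocentres sit on the decalin: quaternary C4 (4α-CH2OH = C18, 4β-CH3 = C19), C5 (α-H), C6 (equatorial α-OH), C8 (α-OH, β-CH3), C9 (β arm) and quaternary C10 (β-CH3), with C4–C5–C6 and C8–C9–C10 contiguous around ring B. Two further centres, C15 (S) and C5′ (S), are adjacent and syn, but five bonds from C9, and the C13=C14 bond is E. Fragile parts are the butenolide (acidic C5′–H, base-sensitive), the C15 carbinol (allylic and next to the lactone, so prone to ionisation and retro-aldol cleavage), the tertiary 8α-hydroxyl (it can cyclise onto C13 under acid) and the alkene geometry. The real difficulties are the oxidation of only one of the two methyl groups at C4, and the control of C15 and C5′ without help from the ring. The key step uses the peri relation across C5 between the equatorial 6α-oxygen on ring B and the equatorial 4α-methyl on ring A: a silicon atom on O6 can reach a C18–H bond in a chair six-membered array, whereas C19 and the C10 methyl lie on the β face out of reach.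

## Logic of the disconnections

**C15–C5′ (19 ⇒ 18 ⇒ 14 + 16).** After three O–Si bonds (19 to 18), the C15–C5′ bond is cut, through 17, to give 14 and 16. This is the only C–C bond between heterocycle and terpene, and cutting it removes both side-chain stereocentres at once; 14 holds every ring stereocentre. The demand is heavy: the ring cannot bias the aldehyde face, so the forward step needs a chiral catalyst for the absolute sense at C15 and an open transition state for the syn relation to C5′. The other hydroxyls must be silylated because the Lewis acid does not tolerate them.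

**Functional-group level (14 ⇒ 13 ⇒ 12).** No skeletal bond is cut; three O–Si bonds and the oxidation level of C15 are adjusted. The reason is that 12 is exactly what oxidative release from silicon delivers, so no protecting group has to survive the key step for later use. The forward oxidation must pick the allylic primary hydroxyl over the neopentyl C18 hydroxyl, and the silylation of 13 must not enolise the enal.

**C18–O ⇒ C18–Si ⇒ C18–H (12 ⇒ 11 ⇒ 10).** The C18–O bond is traced to a C18–Si bond in 11, and this to a C18–H bond in 10. The cut erases the C4 stereocentre and the C18 oxygen, so C4 becomes an ordinary gem-dimethyl carbon of a natural labdane. The forward step must choose C18 over C19, C20 and C17, which only the geometry of the 6α-O–Si tether can do. The spectators are chosen for this step: 10 holds a single Si–H bond, O8 is capped, and C15 carries a silyl ether and not an ester, because low-valent rhodium with a hydrosilane can ionise or reduce an allylic ester.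

**O–Si bonds (10 ⇒ 8 + 9; 8 ⇒ 7 ⇒ 5).** Three hydroxyls of different class must be told apart: tertiary O8, primary allylic O15 and hindered secondary O6. The forward order uses intrinsic rates only: exhaustive silylation then selective methanolysis (via 6) keeps the tertiary ether, a chlorosilane picks the primary hydroxyl, and O6 is left as the only free hydroxyl for 9.

**C8–O, C17–H and C15–H (5 ⇒ 4 ⇒ 3).** The tertiary 8α-carbinol with its β-methyl is traced to the spiro-epoxide of 4 and this to the exocyclic alkene of 3; the same hydride step also returns C15 to the ester level. The gain is that C8 becomes sp2, as in the natural series. The forward epoxidation must come from the α face and must ignore C13=C14, which is why that alkene is held as an electron-poor enoate at this stage.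

**C13=C14 and C13–C14 (3 ⇒ 2 ⇒ 1).** The alkene is cut by olefination logic to the methyl ketone 2, which comes from 1 by loss of C14 and C15. This replaces a poorly selective allylic transposition at a centre carrying CH3 and CH2R with an olefination whose isomers can be separated early, and it ends at 1, which supplies C5, C6, C9 and C10 and the precursor of C8. The demands are E selectivity and a cleavage that spares the 8(17)-alkene and the 6α-hydroxyl.

**O–Si (16 ⇒ 15).** The C5′ nucleophile is the silyl dienol ether of 15; the only demand is anhydrous handling.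

## Other disconnections considered

**Alternative 1:** Ring A is cut at C3–C4 and C18–O. In the forward sense the aldoxime A1, built on a chiral-pool cyclohexenone with a C5 isopropenyl group, would be oxidised with NaOCl to the nitrile oxide, which adds across the isopropenyl group to give the isoxazoline-fused decalenone A2.
- In favour: the (3+2) cycloaddition is concerted, its regiochemistry is fixed by the tether, and it creates quaternary C4 with C18 already oxygenated.
- Against: A2 has no C6 oxygen, carries a C3 function that must be removed, has a C7=C8 enone where the 8α-carbinol is needed, and has a C9 ketone that must become a C9–H bearing a seven-carbon arm. Which of CH3 and CH2O ends up α at C4 depends on the rotamer of the isopropenyl group and is not assured.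
- Comparison: on structure the chosen plan inherits five ring stereocentres from 1, while A2 inherits one. On mechanism the cycloaddition is the more dependable bond-forming event, and it does not depend on one natural product, so it also gives access to the antipode and analogues; on these two points the alternative is the better. On step economy the chosen plan should be far shorter.

**Alternative 2:** Both rings are cut at C4–C5 and C9–C10. Cp2TiCl (trivalent titanium) would open the epoxide of the acyclic epoxy diene A3 to the C4 radical, which cyclises twice and ends as the 8(17)-alkene in decalin A4.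
- In favour: two rings, two C–C bonds and up to four stereocentres in one step. A4 already has the 18-hydroxyl, the 6α-oxygen and the exocyclic alkene that would give the 8α-carbinol by the chemistry of steps 3 and 4.
- Against: at the planar C4 radical CH3 and CH2OTi differ little, so C4 control is intrinsically weak. The C6 silyloxy group alone must dictate the absolute folding, and early termination competes. A3 needs its own enantioselective synthesis, and the arm of A4 must still be extended to the enal.
- Comparison: in skeletal construction the alternative is clearly the better, and it equals the chosen plan in delivering C18–OH and C6–O together. In stereocontrol at C4 the tether-enforced delivery of the chosen plan should be the more secure. The step count would probably be higher, but the route would be fully synthetic.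

**Alternative 3:** Ring B is cut at C7–C8. Al(OtBu)3 would promote the α-ketol rearrangement of hydrindane A5, in which C7 shifts from C9 to the acetyl carbon to give decalinone A6 with the 8α-carbinol and a C9 ketone.
- In favour: the shift is suprafacial and chelate-controlled, driven by ring expansion, and needs no transition metal.
- Against: A5 must already contain C4, C5, C6 and C10, so the key step does not address the hardest centre. Migration of C10 instead of C7 is a plausible competitor, and the rearrangement is reversible. The C9 ketone of A6, flanked by two fully substituted carbons, must then accept the arm and lose its oxygen with control of H9.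
- Comparison: the alternative sets only C8, which the chosen plan sets in two routine steps. In predictability of the stereochemical outcome at that centre it is equal or better if the regiochemistry holds. In step economy it is worse.

Key step: step 8

Remark on the chemistry: labdane numbering is used (C18 = 4α-methyl, C19 = 4β-methyl, butenolide atoms primed, C5′ bonded to C15), 1 is the (13S)-6α-hydroxy compound of the normal series, and because C9 is too remote to bias C15 and C5′ their absolute configuration is assigned to catalyst control in step 13.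

## Route

Step 1
Reactants: 1 larixol, (13S)-labda-8(17),14-diene-6α,13-diol
Product: 2 6α-hydroxy-14,15-dinorlabd-8(17)-en-13-one
Conditions: KMnO4 (4 equiv, in portions), acetone/H2O, 0 °C
Reagents that add atoms: none
Why: Permanganate oxidative cleavage of a tertiary vinyl carbinol to the methyl ketone (dihydroxylation, glycol cleavage, loss of C14 and C15 as CO2); the monosubstituted alkene next to the hydroxyl should react before the hindered 8(17)-alkene, and low temperature should spare the 6α-hydroxyl. No stereocentre is touched.

Step 2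
Reactants: 2 6α-hydroxy-14,15-dinorlabd-8(17)-en-13-one
Product: 3 ethyl (13E)-6α-hydroxylabda-8(17),13-dien-15-oate
Conditions: (EtO)2P(O)CH2CO2Et (3 equiv), NaH (3.5 equiv), THF, 0 to 60 °C
Reagents that add atoms: triethyl phosphonoacetate, CCOC(=O)CP(=O)(OCC)OCC
Why: Horner–Wadsworth–Emmons olefination of a methyl ketone; the ester should settle anti to the larger C12 methylene, so the E isomer should predominate and the Z isomer is removed by chromatography at this stage. Excess base covers the free hydroxyl.

Step 3
Reactants: 3 ethyl (13E)-6α-hydroxylabda-8(17),13-dien-15-oate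
Product: 4 ethyl (13E)-8α,17-epoxy-6α-hydroxylabd-13-en-15-oate
Conditions: mCPBA (1.2 equiv), NaHCO3, CH2Cl2, 0 °C
Reagents that add atoms: 3-chloroperoxybenzoic acid (mCPBA), O=C(OO)c1cccc(Cl)c1
Why: Prilezhaev epoxidation; the enoate alkene is too electron-poor to react, and the peracid should approach C8=C17 from the α face because the β face is screened by the axial C10 methyl and the 6α-hydroxyl can hydrogen-bond the reagent. This sets C8 with oxygen α.

Step 4
Reactants: 4 ethyl (13E)-8α,17-epoxy-6α-hydroxylabd-13-en-15-oate
Product: 5 (13E)-labd-13-ene-6α,8α,15-triol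
Conditions: LiAlH4 (4 equiv), THF, 0 °C to rt
Reagents that add atoms: none
Why: Hydride reduction; the epoxide is opened at the unhindered C17 methylene (SN2), which leaves the 8α-oxygen in place (8α-OH, 8β-CH3), and the enoate is reduced 1,2 to the E allylic alcohol.

Step 5
Reactants: 5 (13E)-labd-13-ene-6α,8α,15-triol
Product: 7 (13E)-8α-(trimethylsilyloxy)labd-13-ene-6α,15-diol, via tris(trimethylsilyl) ether 6 (not isolated)
Conditions: TMSOTf (3.6 equiv), 2,6-lutidine, CH2Cl2, −78 to 0 °C; then K2CO3 (0.2 equiv), MeOH, 0 °C
Reagents that add atoms: trimethylsilyl trifluoromethanesulfonate, C[Si](C)(C)OS(=O)(=O)C(F)(F)F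
Why: Exhaustive silylation then selective methanolysis; primary and secondary trimethylsilyl ethers are cleaved by methanolic carbonate much faster than a tertiary one, so only O8 should stay capped.

Step 6
Reactants: 7 (13E)-8α-(trimethylsilyloxy)labd-13-ene-6α,15-diol
Product: 8 (13E)-15-(tert-butyldimethylsilyloxy)-8α-(trimethylsilyloxy)labd-13-en-6α-ol
Conditions: TBSCl (1.1 equiv), imidazole, CH2Cl2, 0 °C
Reagents that add atoms: tert-butyldimethylsilyl chloride, CC(C)(C)[Si](C)(C)Cl
Why: Chlorosilane silylation; the unhindered primary allylic hydroxyl reacts well before the 6α-hydroxyl, which is shielded by the peri C18 methyl and the ring fusion.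

Step 7
Reactants: 8 (13E)-15-(tert-butyldimethylsilyloxy)-8α-(trimethylsilyloxy)labd-13-en-6α-ol; 9 diethylsilane
Product: 10 (13E)-15-(tert-butyldimethylsilyloxy)-6α-(diethylsilyloxy)-8α-(trimethylsilyloxy)labd-13-ene (the 6-O-diethylhydrosilyl ether)
Conditions: [Ir(cod)OMe]2 (0.5 mol %), THF, rt; volatiles removed in vacuo
Reagents that add atoms: none
Why: Iridium-catalysed dehydrogenative O-silylation of an alcohol with a dihydrosilane; one Si–H bond is used and H2 leaves, the second Si–H bond is kept, and the neutral conditions leave both silyl ethers and the alkene alone.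

Step 8
Reactants: 10 (13E)-15-(tert-butyldimethylsilyloxy)-6α-(diethylsilyloxy)-8α-(trimethylsilyloxy)labd-13-ene
Product: 11 C18-silylated oxasilinane: (13E)-15-(tert-butyldimethylsilyloxy)-8α-(trimethylsilyloxy)labd-13-ene with a diethylsilanediyl bridge from O6α to C18 (the 4α-CH2)
Conditions: [RhCl(cod)]2 (2.5 mol %), Xantphos (6 mol %), norbornene (2 equiv), THF, 100 °C, sealed tube
Reagents that add atoms: none
Why: The Si–H bond of 10 adds oxidatively to monovalent rhodium bearing Xantphos, norbornene inserts into Rh–H and norbornane is lost, and the resulting monovalent rhodium silyl cleaves a C18–H bond by oxidative addition (seven-membered rhodacycle, trivalent rhodium) before C–Si reductive elimination releases 11. The closest known reaction type is the rhodium/Xantphos-catalysed silylation of a δ methyl C–H bond in diethylhydrosilyl ethers of alcohols, which gives 1,4-diols after oxidation; here the tether starts at a secondary ring carbinol, and the rigid trans-decalin supplies the preorganisation that geminal substitution supplies in the known cases. One ring closes, the 1-oxa-2-silacyclohexane O6–Si–C18–C4–C5–C6, by C–Si reductive elimination from the rhodacycle (an intramolecular dehydrogenative C(sp3)–H silylation), as a chair fused across C4–C5–C6. One stereocentre appears, C4, because only one of its two methyl groups is silylated; it is controlled by the fixed equatorial 6α configuration of the tether oxygen, which lies about 2.5 Å from the 4α-methyl through two gauche torsions of opposite sign. The step needs site selectivity among C18, C19, C20 and C17: C19 could close only a twist-boat, C20 and C17 lie anti to O6 along C6–C5–C10 and C6–C7–C8, and no γ C–H bond exists because C4, C8 and C10 are fully substituted. Secondary C–H bonds are not expected to react under these conditions, 10 holds a single Si–H bond and no allylic ester, and the strained norbornene should take up hydrogen before the hindered C13=C14 bond does. No skeletal bond is formed and no existing stereocentre is touched.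

Step 9
Reactants: 11 C18-silylated oxasilinane
Product: 12 (13E)-labd-13-ene-6α,8α,15,18-tetraol
Conditions: 30% H2O2, KHCO3, TBAF, THF/MeOH, 50 °C
Reagents that add atoms: hydrogen peroxide, OO
Why: Tamao–Fleming oxidation; fluoride makes the alkoxysilane hypervalent, hydroperoxide adds and C18 migrates from silicon to oxygen with retention, so C18–Si becomes C18–OH and O6 is released. The same fluoride removes the trimethylsilyl and tert-butyldimethylsilyl ethers, and the isolated alkene is inert to basic peroxide.

Step 10
Reactants: 12 (13E)-labd-13-ene-6α,8α,15,18-tetraol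
Product: 13 (13E)-6α,8α,18-trihydroxylabd-13-en-15-al
Conditions: MnO2 (20 equiv), acetone, rt
Reagents that add atoms: none
Why: Manganese dioxide oxidation is selective for allylic alcohols; the neopentyl C18, secondary C6 and tertiary C8 hydroxyls are not activated, and the E geometry should be kept.

Step 11
Reactants: 13 (13E)-6α,8α,18-trihydroxylabd-13-en-15-al
Product: 14 (13E)-6α,8α,18-tris(triethylsilyloxy)labd-13-en-15-al
Conditions: TESOTf (3.6 equiv), 2,6-lutidine, CH2Cl2, −78 to −20 °C
Reagents that add atoms: triethylsilyl trifluoromethanesulfonate, CC[Si](CC)(CC)OS(=O)(=O)C(F)(F)F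
Why: Silyl triflate silylation with a hindered pyridine base covers primary, secondary and tertiary hydroxyls at low temperature, where γ-deprotonation of the enal to a silyl dienol ether is slow.

Step 12
Reactants: 15 4-methylfuran-2(5H)-one
Product: 16 4-methyl-2-(trimethylsilyloxy)furan
Conditions: TMSOTf (1.1 equiv), Et3N, Et2O, 0 °C; distillation
Reagents that add atoms: trimethylsilyl trifluoromethanesulfonate, C[Si](C)(C)OS(=O)(=O)C(F)(F)F
Why: Soft enolisation; O-silylation of the lactone carbonyl and loss of the acidic C5 proton give the aromatic 2-silyloxyfuran.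

Step 13
Reactants: 14 (13E)-6α,8α,18-tris(triethylsilyloxy)labd-13-en-15-al; 16 4-methyl-2-(trimethylsilyloxy)furan
Product: 18 (13E,15S)-15-[(2S)-3-methyl-5-oxo-2,5-dihydrofuran-2-yl]-6α,8α,18-tris(triethylsilyloxy)labd-13-en-15-ol, via O-trichlorosilyl aldolate 17 (not isolated)
Conditions: SiCl4 (1.5 equiv), (R,R)-N,N′-bis(3,5-dimethyl-4-oxido-3,5-dihydro-4H-dinaphtho[2,1-d:1′,2′-f][1,3,2]diazaphosphepin-4-yl)-N,N′-dimethylpentane-1,5-diamine (5 mol %), iPr2NEt (0.2 equiv), CH2Cl2, −78 °C; aqueous work-up
Reagents that add atoms: none
Why: Catalytic enantioselective vinylogous Mukaiyama aldol reaction; the chiral bisphosphoramide binds SiCl4 to give a cationic chiral silicon Lewis acid that activates the conjugated aldehyde, and 16 attacks through C5 in an open transition state. The (R,R) catalyst is chosen for Re-face attack (15S; its mirror image is used if the facial sense proves opposite for this enal), and the antiperiplanar approach preferred by furan dienolates should place the ring oxygen syn to the new hydroxyl (5′S).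

Step 14
Reactants: 18 (13E,15S)-15-[(2S)-3-methyl-5-oxo-2,5-dihydrofuran-2-yl]-6α,8α,18-tris(triethylsilyloxy)labd-13-en-15-ol
Product: 19 (13E,15S)-15-[(2S)-3-methyl-5-oxo-2,5-dihydrofuran-2-yl]labd-13-ene-6α,8α,15,18-tetraol (CNP0255788.1)
Conditions: HF·pyridine, pyridine, THF, 0 °C to rt
Reagents that add atoms: none
Why: Fluoride desilylation under buffered, non-basic conditions removes the three triethylsilyl ethers (the tertiary one last) without epimerising C5′ or ionising the allylic C15 carbinol.

## Compound list

1 | larixol, (13S)-labda-8(17),14-diene-6α,13-diol | C=C[C@@](C)(O)CC[C@@H]1[C@@]2(C)CCCC(C)(C)[C@@H]2[C@@H](O)CC1=C | starting material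
2 | 6α-hydroxy-14,15-dinorlabd-8(17)-en-13-one | CC(=O)CC[C@@H]1[C@@]2(C)CCCC(C)(C)[C@@H]2[C@@H](O)CC1=C | intermediate
3 | ethyl (13E)-6α-hydroxylabda-8(17),13-dien-15-oate | CCOC(=O)/C=C(\C)CC[C@@H]1[C@@]2(C)CCCC(C)(C)[C@@H]2[C@@H](O)CC1=C | intermediate
4 | ethyl (13E)-8α,17-epoxy-6α-hydroxylabd-13-en-15-oate | CCOC(=O)/C=C(\C)CC[C@@H]1[C@@]2(C)CCCC(C)(C)[C@@H]2[C@@H](O)C[C@@]1(C3)O3 | intermediate
5 | (13E)-labd-13-ene-6α,8α,15-triol | OC/C=C(\C)CC[C@@H]1[C@@]2(C)CCCC(C)(C)[C@@H]2[C@@H](O)C[C@@]1(C)O | intermediate
6 | (13E)-6α,8α,15-tris(trimethylsilyloxy)labd-13-ene | C[Si](C)(C)OC/C=C(\C)CC[C@@H]1[C@@]2(C)CCCC(C)(C)[C@@H]2[C@@H](O[Si](C)(C)C)C[C@@]1(C)O[Si](C)(C)C | intermediate (not isolated)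
7 | (13E)-8α-(trimethylsilyloxy)labd-13-ene-6α,15-diol | OC/C=C(\C)CC[C@@H]1[C@@]2(C)CCCC(C)(C)[C@@H]2[C@@H](O)C[C@@]1(C)O[Si](C)(C)C | intermediate
8 | (13E)-15-(tert-butyldimethylsilyloxy)-8α-(trimethylsilyloxy)labd-13-en-6α-ol | CC(C)(C)[Si](C)(C)OC/C=C(\C)CC[C@@H]1[C@@]2(C)CCCC(C)(C)[C@@H]2[C@@H](O)C[C@@]1(C)O[Si](C)(C)C | intermediate
9 | diethylsilane | CC[SiH2]CC | starting material
10 | (13E)-15-(tert-butyldimethylsilyloxy)-6α-(diethylsilyloxy)-8α-(trimethylsilyloxy)labd-13-ene | CC(C)(C)[Si](C)(C)OC/C=C(\C)CC[C@@H]1[C@@]2(C)CCCC(C)(C)[C@@H]2[C@@H](O[SiH](CC)CC)C[C@@]1(C)O[Si](C)(C)C | intermediate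
11 | C18-silylated oxasilinane (diethylsilanediyl bridge O6α–C18; 15-OTBS, 8α-OTMS, 13E) | CC(C)(C)[Si](C)(C)OC/C=C(\C)CC[C@@H]1[C@@]2(C)CCC[C@@](C)(C[Si]3(CC)CC)[C@@H]2[C@@H](O3)C[C@@]1(C)O[Si](C)(C)C | intermediate
12 | (13E)-labd-13-ene-6α,8α,15,18-tetraol | OC/C=C(\C)CC[C@@H]1[C@@]2(C)CCC[C@@](C)(CO)[C@@H]2[C@@H](O)C[C@@]1(C)O | intermediate
13 | (13E)-6α,8α,18-trihydroxylabd-13-en-15-al | O=C/C=C(\C)CC[C@@H]1[C@@]2(C)CCC[C@@](C)(CO)[C@@H]2[C@@H](O)C[C@@]1(C)O | intermediate
14 | (13E)-6α,8α,18-tris(triethylsilyloxy)labd-13-en-15-al | O=C/C=C(\C)CC[C@@H]1[C@@]2(C)CCC[C@@](C)(CO[Si](CC)(CC)CC)[C@@H]2[C@@H](O[Si](CC)(CC)CC)C[C@@]1(C)O[Si](CC)(CC)CC | intermediate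
15 | 4-methylfuran-2(5H)-one | CC1=CC(=O)OC1 | starting material
16 | 4-methyl-2-(trimethylsilyloxy)furan | Cc1coc(O[Si](C)(C)C)c1 | intermediate
17 | (13E,15S)-15-[(2S)-3-methyl-5-oxo-2,5-dihydrofuran-2-yl]-15-(trichlorosilyloxy)-6α,8α,18-tris(triethylsilyloxy)labd-13-ene | CC1=CC(=O)O[C@@H]1[C@@H](O[Si](Cl)(Cl)Cl)/C=C(\C)CC[C@@H]1[C@@]2(C)CCC[C@@](C)(CO[Si](CC)(CC)CC)[C@@H]2[C@@H](O[Si](CC)(CC)CC)C[C@@]1(C)O[Si](CC)(CC)CC | intermediate (not isolated)
18 | (13E,15S)-15-[(2S)-3-methyl-5-oxo-2,5-dihydrofuran-2-yl]-6α,8α,18-tris(triethylsilyloxy)labd-13-en-15-ol | CC1=CC(=O)O[C@@H]1[C@@H](O)/C=C(\C)CC[C@@H]1[C@@]2(C)CCC[C@@](C)(CO[Si](CC)(CC)CC)[C@@H]2[C@@H](O[Si](CC)(CC)CC)C[C@@]1(C)O[Si](CC)(CC)CC | intermediate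
19 | (13E,15S)-15-[(2S)-3-methyl-5-oxo-2,5-dihydrofuran-2-yl]labd-13-ene-6α,8α,15,18-tetraol (CNP0255788.1) | CC1=CC(=O)O[C@@H]1[C@@H](O)/C=C(\C)CC[C@@H]1[C@@]2(C)CCC[C@@](C)(CO)[C@@H]2[C@@H](O)C[C@@]1(C)O | target

## Step count and least certain steps

Total: 14 steps. Longest linear sequence: 13 steps (steps 1 to 11, 13 and 14); step 12 is a one-step side branch.

**Step 8 (key step).** The C18–H oxidative addition may be too slow, because the tether starts at a secondary carbinol without geminal assistance. Hydrosilylation of norbornene by the rhodium silyl, or rhodium-hydride migration of the C13=C14 bond towards the silyl enol ether, could then take over.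
Fallback (from 8, back at 12): NOCl in pyridine would convert the free 6α-hydroxyl of 8 into the 6α-nitrite ester F1. Irradiation at about 350 nm (Barton nitrite photolysis) would give the 6α-alkoxyl radical, which abstracts a C18 hydrogen through a six-membered transition state for the same geometric reason; NO recombination and tautomerisation would give the C18 aldoxime F2. Buffered TiCl3 would unmask the aldehyde, held as the 6α,18-lactol F3. NaBH4 would open this to the bis-silylated 6α,18-diol F4, and TBAF would return 12.

**Step 13.** Facial control by the catalyst may be incomplete with a β,β-disubstituted enal, and the methyl group next to the reacting furan carbon may erode the syn preference; addition may also be slow.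
Fallback (from 14, back at 19): an Evans syn aldol reaction of 14 with the dibutylboron enolate (Bu2BOTf, Et3N) of (R)-4-benzyl-3-[(4-methoxybenzyloxy)acetyl]oxazolidin-2-one would set both centres under auxiliary control and give the syn glycolate adduct F5. Me(MeO)NH·HCl with AlMe3 would give the Weinreb amide F6, TESOTf its C15 silyl ether F7, MeMgBr the methyl ketone F8, and DDQ the α-hydroxy ketone F9. Ketenylidenetriphenylphosphorane (O-acylation, then intramolecular Wittig reaction) would close the ring to the tetrakis(triethylsilyl) butenolide F10, and HF·pyridine would give 19.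

**Step 2.** E/Z discrimination may be poor because CH3 and the C12 methylene differ little in size, and the isomers may co-elute.
Fallback (from 2, back at 5): kinetic enolisation of 2 at the methyl group (LDA), trapping with ClP(O)(OEt)2 and elimination with more LDA would give the terminal alkyne F11. mCPBA and then LiAlH4, as in steps 3 and 4, would give the epoxy alkyne F12 and the alkynyl diol F13. Zirconium-catalysed carboalumination (AlMe3, Cp2ZrCl2) and quenching of the alkenylalane with paraformaldehyde would give 5; the syn addition of methyl and aluminium fixes the E geometry.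

**Step 1.** Over-oxidation may compete with the cleavage: attack on the 8(17)-alkene, or oxidation of the 6α-hydroxyl to the ketone.
Fallback (from 1, back at 2): hydroxyl-directed epoxidation with VO(acac)2 and tBuOOH, which the tertiary allylic hydroxyl should direct to C14=C15, would give the 14,15-epoxide F14. H5IO6 in aqueous THF would open it to the triol and cleave both C–C bonds to give 2.

## Further compounds

F1 | step 8 | 6α-nitrite ester of 8 | CC(C)(C)[Si](C)(C)OC/C=C(\C)CC[C@@H]1[C@@]2(C)CCCC(C)(C)[C@@H]2[C@@H](ON=O)C[C@@]1(C)O[Si](C)(C)C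
F2 | step 8 | C18 aldoxime, (13E)-15-(tert-butyldimethylsilyloxy)-6α-hydroxy-8α-(trimethylsilyloxy)labd-13-en-18-al oxime | CC(C)(C)[Si](C)(C)OC/C=C(\C)CC[C@@H]1[C@@]2(C)CCC[C@@](C)(C=NO)[C@@H]2[C@@H](O)C[C@@]1(C)O[Si](C)(C)C
F3 | step 8 | 6α,18-lactol (6α,18-epoxy-18-ol; 15-OTBS, 8α-OTMS) | CC(C)(C)[Si](C)(C)OC/C=C(\C)CC[C@@H]1[C@@]2(C)CCC[C@@](C)(C3O)[C@@H]2[C@@H](O3)C[C@@]1(C)O[Si](C)(C)C
F4 | step 8 | (13E)-15-(tert-butyldimethylsilyloxy)-8α-(trimethylsilyloxy)labd-13-ene-6α,18-diol | CC(C)(C)[Si](C)(C)OC/C=C(\C)CC[C@@H]1[C@@]2(C)CCC[C@@](C)(CO)[C@@H]2[C@@H](O)C[C@@]1(C)O[Si](C)(C)C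
F5 | step 13 | syn glycolate aldol adduct with (R)-4-benzyloxazolidin-2-one auxiliary (C5′–OPMB, C15–OH) | COc1ccc(CO[C@@H](C(=O)N2[C@H](Cc3ccccc3)COC2=O)[C@@H](O)/C=C(\C)CC[C@@H]4[C@@]5(C)CCC[C@@](C)(CO[Si](CC)(CC)CC)[C@@H]5[C@@H](O[Si](CC)(CC)CC)C[C@@]4(C)O[Si](CC)(CC)CC)cc1
F6 | step 13 | Weinreb amide (N-methoxy-N-methyl amide; C15–OH free) | COc1ccc(CO[C@@H](C(=O)N(C)OC)[C@@H](O)/C=C(\C)CC[C@@H]2[C@@]3(C)CCC[C@@](C)(CO[Si](CC)(CC)CC)[C@@H]3[C@@H](O[Si](CC)(CC)CC)C[C@@]2(C)O[Si](CC)(CC)CC)cc1
F7 | step 13 | C15 triethylsilyl ether of the Weinreb amide | COc1ccc(CO[C@@H](C(=O)N(C)OC)[C@@H](O[Si](CC)(CC)CC)/C=C(\C)CC[C@@H]2[C@@]3(C)CCC[C@@](C)(CO[Si](CC)(CC)CC)[C@@H]3[C@@H](O[Si](CC)(CC)CC)C[C@@]2(C)O[Si](CC)(CC)CC)cc1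
F8 | step 13 | α-(4-methoxybenzyloxy) methyl ketone | COc1ccc(CO[C@@H](C(C)=O)[C@@H](O[Si](CC)(CC)CC)/C=C(\C)CC[C@@H]2[C@@]3(C)CCC[C@@](C)(CO[Si](CC)(CC)CC)[C@@H]3[C@@H](O[Si](CC)(CC)CC)C[C@@]2(C)O[Si](CC)(CC)CC)cc1
F9 | step 13 | α-hydroxy methyl ketone | O[C@@H](C(C)=O)[C@@H](O[Si](CC)(CC)CC)/C=C(\C)CC[C@@H]1[C@@]2(C)CCC[C@@](C)(CO[Si](CC)(CC)CC)[C@@H]2[C@@H](O[Si](CC)(CC)CC)C[C@@]1(C)O[Si](CC)(CC)CC
F10 | step 13 | tetrakis(triethylsilyl) ether of 19 | CC1=CC(=O)O[C@@H]1[C@@H](O[Si](CC)(CC)CC)/C=C(\C)CC[C@@H]1[C@@]2(C)CCC[C@@](C)(CO[Si](CC)(CC)CC)[C@@H]2[C@@H](O[Si](CC)(CC)CC)C[C@@]1(C)O[Si](CC)(CC)CC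
F11 | step 2 | terminal alkyne from 2 (6α-hydroxy, 8(17)-ene, C12–C≡CH) | C#CCC[C@@H]1[C@@]2(C)CCCC(C)(C)[C@@H]2[C@@H](O)CC1=C
F12 | step 2 | 8α,17-epoxy alkyne | C#CCC[C@@H]1[C@@]2(C)CCCC(C)(C)[C@@H]2[C@@H](O)C[C@@]1(C3)O3
F13 | step 2 | alkynyl 6α,8α-diol | C#CCC[C@@H]1[C@@]2(C)CCCC(C)(C)[C@@H]2[C@@H](O)C[C@@]1(C)O
F14 | step 1 | 14,15-epoxylarixol (C14 epimers) | C1OC1[C@@](C)(O)CC[C@@H]2[C@@]3(C)CCCC(C)(C)[C@@H]3[C@@H](O)CC2=C
A1 | alternative 1 | aldoxime precursor on the isopropenyl cyclohexenone | O=C1C(C)=CC[C@@H](C(C)=C)[C@]1(C)CCC=NO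
A2 | alternative 1 | isoxazoline-fused decalenone | O=C1C(C)=CC[C@H]2[C@]3(C)CON=C3CC[C@]12C
A3 | alternative 2 | acyclic epoxy diene (E,E; 6-OTBS; PMB ether) | CC1(CO1)CCC/C(C)=C/[C@@H](O[Si](C)(C)C(C)(C)C)C/C(C)=C/CCOCc1ccc(OC)cc1
A4 | alternative 2 | 18-hydroxy-6α-silyloxy decalin with 8(17)-alkene and C11–C12 arm | COc1ccc(COCC[C@@H]2[C@@]3(C)CCC[C@@](C)(CO)[C@@H]3[C@@H](O[Si](C)(C)C(C)(C)C)CC2=C)cc1
A5 | alternative 3 | 9α-hydroxy-9β-acetyl hydrindane | CC(=O)[C@]1(O)[C@@]2(C)CCC[C@@](C)(COCc3ccccc3)[C@@H]2[C@@H](O[Si](C)(C)C(C)(C)C)C1
A6 | alternative 3 | 8α-hydroxy-8β-methyl decalin-9-one | O=C1[C@@]2(C)CCC[C@@](C)(COCc3ccccc3)[C@@H]2[C@@H](O[Si](C)(C)C(C)(C)C)C[C@@]1(C)O
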